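## Retrosynthetic overview
- Abyssinone-IV (2S) is the 3',5'-diprenyl derivative of the licorice flavanone (S)-liquiritigenin. All three rings and the C2 stereocentre are already in that commercial chiral starting material, so no ring is formed in this route.
- Disconnect the two aryl–prenyl C–C bonds to a 3',5'-dibromophenol. These are made in one photochemical Ni/Ir dual-catalytic double cross-coupling with potassium prenyltrifluoroborate.
- Disconnect the dibromide to ortho-dibromination of the free B-ring phenol, with the more acidic and more nucleophilic 7-OH masked as a MOM ether first.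
- The last step is mild Lewis-acid removal of the MOM group.

Assumptions: (S)-liquiritigenin is purchased (licorice-derived) and is the chiral starting material. The 7-OH (pKa about 7.5) is more acidic than the 4'-OH (pKa about 10), so it is protected selectively under mild base at low temperature.

## Route

**Step 1**
Reactants: 1 (S)-liquiritigenin; 2 chloromethyl methyl ether
Product: 3 (2S)-7-(methoxymethoxy)-2-(4-hydroxyphenyl)chroman-4-one
Conditions: MOMCl (1.0 equiv), i-Pr2NEt (1.1 equiv), THF, −10 → 0 °C, 2 h
Reagents that add atoms: MOMCl, ClCOC (leaves CH2OCH3)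
Why: The more acidic 7-phenol is deprotonated and alkylated preferentially (Williamson-type O-alkylation, as in 7-O-selective alkylation of daidzein). The low temperature and weak amine base leave C2 untouched.

**Step 2**
Reactants: 3; 4 N-bromosuccinimide
Product: 5 (2S)-2-(3,5-dibromo-4-hydroxyphenyl)-7-(methoxymethoxy)chroman-4-one
Conditions: NBS (2.1 equiv), i-Pr2NH (10 mol%), CH2Cl2/MeCN, 0 °C, dark, 1 h
Reagents that add atoms: NBS, O=C1CCC(=O)N1Br (leaves Br)
Why: Amine-catalysed NBS bromination of a para-substituted free phenol is ortho-selective (phenol-directed N-bromoamine delivery), and the MOM-capped A-ring lacks this directing effect. The stereocentre is not involved, and the bromination is acid- and base-light.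

**Step 3**
Reactants: 5; 6 potassium prenyltrifluoroborate
Product: 7 MOM-protected abyssinone-IV, (2S)-2-(4-hydroxy-3,5-bis(3-methylbut-2-enyl)phenyl)-7-(methoxymethoxy)chroman-4-one
Conditions: 6 (3.5 equiv), [Ir{dF(CF3)ppy}2(dtbbpy)]PF6 (2 mol%), NiCl2·glyme (10 mol%), dtbbpy (10 mol%), 2,6-lutidine (2.5 equiv), DMF (0.05 M), blue LEDs (450 nm), rt, 24 h
Reagents that add atoms: potassium prenyltrifluoroborate, CC(C)=CC[B-](F)(F)F.[K+] (leaves two prenyl groups)
Why: Proposed new method: excited Ir(III) oxidises the prenyl-BF3K by single-electron transfer (loss of BF3) to a prenyl radical. Ni(0)(dtbbpy) adds into each C–Br bond ortho to the OH, the radical is captured at its less hindered primary terminus, and C(sp2)–C(sp3) reductive elimination from Ni(III) gives the linear prenyl arene, twice. The closest known reaction is Ni/photoredox cross-coupling of allyl and alkyl trifluoroborates with aryl bromides. The untested features are linear-selective double prenylation of a free 2,6-dibromophenol and use on a racemisation-prone chiral flavanone. The conditions are mild, the only base is weak, and the C2 stereocentre is untouched.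

**Step 4**
Reactants: 7
Product: 8 abyssinone-IV, (2S)-7-hydroxy-2-[4-hydroxy-3,5-bis(3-methylbut-2-enyl)phenyl]chroman-4-one
Conditions: ZnBr2 (4 equiv), n-PrSH (8 equiv), CH2Cl2, 0 °C → rt, 1 h, dark
Reagents that add atoms: none
Why: Lewis-acid/thiol cleavage of the aryl MOM acetal is mild and base-free, so the flavanone cannot ring-open to the chalcone and C2 stays (S). The prenyl alkenes and the free phenols survive.

## Compound list
1 | (S)-liquiritigenin, (2S)-7-hydroxy-2-(4-hydroxyphenyl)chroman-4-one | Oc1ccc([C@@H]2CC(=O)c3ccc(O)cc3O2)cc1 | starting material
2 | chloromethyl methyl ether | ClCOC | starting material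
3 | (2S)-7-MOM-liquiritigenin | Oc1ccc([C@@H]2CC(=O)c3ccc(OCOC)cc3O2)cc1 | intermediate
4 | N-bromosuccinimide | O=C1CCC(=O)N1Br | starting material
5 | (2S)-3',5'-dibromo-7-MOM-liquiritigenin | Oc1c(Br)cc([C@@H]2CC(=O)c3ccc(OCOC)cc3O2)cc1Br | intermediate
6 | potassium prenyltrifluoroborate | CC(C)=CC[B-](F)(F)F.[K+] | starting material
7 | (2S)-7-MOM-abyssinone-IV | CC(C)=CCc1cc([C@@H]2CC(=O)c3ccc(OCOC)cc3O2)cc(CC=C(C)C)c1O | intermediate
8 | abyssinone-IV | CC(C)=CCc1cc([C@@H]2CC(=O)c3ccc(O)cc3O2)cc(CC=C(C)C)c1O | target

## Totals
Total steps: 4. Longest linear sequence: 4 (from 1).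

## Three steps most likely to fail
1. **Step 3 (proposed new method).** Risks are incomplete double coupling, protodebromination, branched (reverse-prenyl) products, and phenoxide quenching of the photocatalyst.
 Fallback: thermal Pd-catalysed Suzuki–Miyaura coupling of 5 with B-prenyl-9-BBN or prenyl-Bpin (known chemistry, no light, mild K3PO4 as base).
2. **Step 2.** The 7-OMOM A-ring is a 1,3-dialkoxyarene and may compete for bromine, giving A-ring bromides.
 Fallback: start from (S)-liquiritin (the 7-O-glucoside), which masks 7-OH and deactivates the A-ring and also removes Step 1. Carry out the same bromination and Step 3 coupling, then cleave the glycoside with β-glucosidase at pH 5 and 37 °C.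
3. **Step 4.** The acid-labile prenylphenol could cyclise to a chroman, or the thiol could add to a prenyl alkene.
 Fallback: mask 7-OH in Step 1 as its 2-nitrobenzyl ether (2-nitrobenzyl bromide, K2CO3) instead of MOM, and remove it in the last step by 365 nm photolysis in neutral MeCN.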